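**Plan**

1. Numbering follows the target: ring A is C1–C5 with C10, ring B is C5–C10, C14 sits on C4, C15 on C5, the side chain is C11 (C12 ester carbon, C13 methyl); β is the face of C15, and the decalin names below use these locants.
2. Retrosynthetic cuts, in order: the C3–O angelate ester; the C7–C11 bond (propanoate unit on the α-carbon of the C8 enone); C5–C6, with C3–C8 rejoined (retro anionic oxy-Cope); the C8–vinyl bond; the Diels–Alder bonds C3–C8 and C9–C10.
3. Enabling feature: in ring B the C8 carbonyl lies two atoms (through C9) from the fusion carbon C10, C6–C7 is a two-carbon unit on quaternary C5, and H10 and C15 are cis across the C5–C10 fusion. Such a cis-decalin is the [3,3] product of a 2-vinylbicyclo[2.2.2]oct-5-en-2-ol, and C1–C5, C10, O3, C14 and C15 are the atoms of 2,3-dimethylanisole.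
4. Forward: Birch reduction supplies the diene for ring A, a Diels–Alder reaction builds the bicyclo[2.2.2]octene, vinyl addition gives the carbinol, and the oxy-Cope step closes ring B (C5–C6 formed, C3–C8 broken). Ring A is then adjusted at C4 and C3, the Δ6-enone is iodinated and coupled at C7, and the angelate is attached last.
5. Stereochemistry: C10 from the copper-catalysed Diels–Alder reaction, C5 from the suprafacial [3,3] shift, C4 from A(1,3) strain in an enamine, C3 from hydride delivery anti to C14, C11 from a chiral nickel catalyst, the Z alkene from angelic acid.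

Key step: step 7

Assumption: the Birch reduction is written for the 1-methoxy-2,3-dimethylcyclohexa-1,4-diene isomer; the other dihydro isomer would be conjugated to the same diene 3 in step 2.
Assumption: the antipode of the nickel ligand that gives 11R in step 14 is fixed in a model coupling with 2-iodocyclohex-2-en-1-one.

**Route**

Step 1
Reactants: 1 2,3-dimethylanisole
Product: 2 1-methoxy-2,3-dimethylcyclohexa-1,4-diene
Conditions: Li, liquid NH3, t-BuOH, THF, −78 to −33 °C; MeOH quench
Reagents that add atoms: none
Why: Birch reduction, in which the arene radical anion is protonated at the unsubstituted ortho carbon and then para to it, so that the methoxy group and the neighbouring methyl stay on a tetrasubstituted enol ether and the unconjugated diene results.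

Step 2
Reactants: 2 1-methoxy-2,3-dimethylcyclohexa-1,4-diene
Product: 3 1-methoxy-2,3-dimethylcyclohexa-1,3-diene
Conditions: KOt-Bu (0.3 equiv), DMSO, 25 °C
Reagents that add atoms: none
Why: base-mediated conjugation by prototropic shift through the pentadienyl anion should funnel the dihydroanisole to the most substituted 1-methoxy-1,3-diene, the only isomer that can give the wanted cycloadduct.

Step 3
Reactants: 3 1-methoxy-2,3-dimethylcyclohexa-1,3-diene; 4 3-acryloyl-1,3-oxazolidin-2-one
Product: 5 3-{[(1R,2R,4R)-1-methoxy-5,6-dimethylbicyclo[2.2.2]oct-5-en-2-yl]carbonyl}-1,3-oxazolidin-2-one (acyl group syn to the alkene bridge)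
Conditions: Cu((R,R)-t-Bu-box)(SbF6)2 (10 mol %; from CuCl2, AgSbF6 and 2,2'-(propane-2,2-diyl)bis[(4R)-4-tert-butyl-4,5-dihydro-1,3-oxazole]), CH2Cl2, 4 Å molecular sieves, −40 to 0 °C; chromatography to remove the exo adduct
Reagents that add atoms: none
Why: catalytic enantioselective Diels–Alder reaction in which the s-cis imide chelates divalent copper in a square-planar complex, the (R,R) ligand (mirror image of the (S,S) ligand that gives 2S adducts with simple dienes) leaves the si face of the α-carbon open, and endo addition with the methoxy-bearing diene terminus bonding to the α-carbon (ortho rule) sets both bridgeheads; the exo adduct, which would lead to the antipodal ketone, is removed.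

Step 4
Reactants: 5 the imide adduct
Product: 7 (1R,2R,4R)-1-methoxy-5,6-dimethylbicyclo[2.2.2]oct-5-ene-2-carboxylic acid, via peroxy acid 6 (not isolated)
Conditions: LiOH, H2O2, THF/H2O, 0 °C; aq. Na2SO3; then HCl to pH 3
Reagents that add atoms: hydrogen peroxide, OO
Why: hydroperoxide cleavage of the N-acyl oxazolidinone, in which the hydroperoxide anion attacks the exocyclic carbonyl and the percarboxylate is reduced by sulfite before acidification, so that no free peracid meets the tetrasubstituted alkene.

Step 5
Reactants: 7 the bicyclic acid
Product: 10 (1S,4R)-1-methoxy-5,6-dimethylbicyclo[2.2.2]oct-5-en-2-one, via dilithium enediolate 8 (not isolated), via hydroperoxy acid 9 (not isolated)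
Conditions: LiN(i-Pr)2 (2.2 equiv), THF, 0 °C; O2, −78 °C; cold dilute HCl; crude 9 with Me2NCH(OMe)2, CH2Cl2, 25 °C
Reagents that add atoms: dioxygen, O=O
Why: oxidative decarboxylation through the α-hydroperoxy acid (oxygenation of the carboxylic acid dianion, then decarboxylative fragmentation with loss of CO2 and water), which turns the acrylate unit into a ketene equivalent; loss of the bridgehead methoxide from the dianion is excluded by Bredt's rule.

Step 6
Reactants: 10 the bicyclic ketone; 11 vinylmagnesium bromide
Product: 12 (1S,2R,4R)-1-methoxy-5,6-dimethyl-2-vinylbicyclo[2.2.2]oct-5-en-2-ol (vinyl syn to the alkene bridge)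
Conditions: 10 stirred with anhydrous CeCl3 (1.5 equiv), THF; CH2=CHMgBr, −78 °C; aq. NH4Cl
Reagents that add atoms: none
Why: CeCl3-promoted 1,2-addition of the Grignard reagent (enolisation suppressed) from the carbonyl face that looks at the flat dimethyl-substituted alkene bridge and not at the ethano bridge, which places the vinyl group syn to the alkene and makes C2 R.

Step 7
Reactants: 12 the vinyl carbinol (target numbering: carbinol carbon C8, methoxy bridgehead C3, alkene bridge C4=C5, other bridgehead C10, vinyl C7=C6)
Product: 15 cis-decalin bis(enol ether) with C3=C4 methyl enol ether and C7=C8 trimethylsilyl enol ether, via potassium alkoxide 13 (not isolated), via potassium enolate 14 (not isolated)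
Conditions: KH (1.5 equiv), 18-crown-6 (1.5 equiv), THF, 0 to 25 °C; then Me3SiCl/Et3N, −78 °C; pentane/aq. NaHCO3
Reagents that add atoms: chlorotrimethylsilane, C[Si](C)(C)Cl
Why: KH deprotonates the tertiary alcohol and the crown ether frees alkoxide 13, whose oxyanion weakens the C3–C8 bond so that the 1,5-diene C6=C7–C8–C3–C4=C5 undergoes a concerted [3,3] sigmatropic shift at or below room temperature (anionic oxy-Cope rearrangement; closest precedent: KH/18-crown-6 rearrangements of 1-methoxy-2-vinylbicyclo[2.2.2]oct-5-en-2-ols to cis-fused octalone enolates), helped by the bridgehead methoxy group, which stabilises the developing enol ether at C3. Ring B (C5–C6–C7–C8–C9–C10) closes by suprafacial carbon–carbon bond formation between the vinyl terminus C6 and alkene carbon C5 through the boat-shaped six-atom array that the bicycle enforces, while cleavage of C3–C8 releases ring A as the C3=C4 methyl enol ether. The one new stereocentre, C5, is controlled by the framework: C6 can reach C5 only on the alkene face turned towards the carbinol bridge, which places C15 cis to H10, and because C10 is the bridgehead set in step 3 the absolute configuration (5S,10R in 15) follows. The step needs the vinyl group syn to the C4=C5 bridge, secured by the facial selectivity of step 6, and it needs the enolate regiochemistry to survive, which is intrinsic because the enolate carbon C7 is the former internal vinyl carbon. O-Silylation of 14 stores this regiochemistry as the C7=C8 silyl enol ether.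

Step 8
Reactants: 15 the bis(enol ether)
Product: 16 3-methoxy-4,5β-dimethyl-10βH-decalin-3,6-dien-8-one
Conditions: Pd(OAc)2 (1.05 equiv), dry MeCN, 25 °C
Reagents that add atoms: none
Why: Saegusa–Ito oxidation, in which divalent palladium adds to the silyl enol ether at C7 and β-hydride elimination can only take a hydrogen from C6, so the enone is Δ6 by construction while the tetrasubstituted methyl enol ether is left alone.

Step 9
Reactants: 16 the enone
Product: 17 3-methoxy-4,5β-dimethyl-10βH-decalin-3,6-dien-8-ol (C8 epimers)
Conditions: NaBH4, CeCl3·7H2O, MeOH, −78 to 0 °C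
Reagents that add atoms: none
Why: Luche 1,2-reduction masks the enone as its allylic alcohol so that no C8 carbonyl is present during the enolising steps on ring A, where a 3,8-dione of a cis-decalin could close to a bridged aldol product; the C8 configuration is of no consequence because the alcohol is reoxidised in step 12.

Step 10
Reactants: 17 the allylic alcohol
Product: 20 8-hydroxy-4β,5β-dimethyl-10βH-decal-6-en-3-one (C8 epimers), via ketone epimer mixture 18 (not isolated), via pyrrolidine enamine 19 (not isolated)
Conditions: (CO2H)2 (aq., 0.1 M), THF, 0 °C; extractive work-up; pyrrolidine (3 equiv), TsOH·H2O (5 mol %), benzene, reflux with water separation; then AcOH/NaOAc buffer (pH 5), THF/H2O, 0 °C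
Reagents that add atoms: water, O
Why: enol ether hydrolysis, which by itself does not control C4, followed by enamine formation under equilibrating conditions and kinetic hydrolysis: in the less substituted C2=C3 enamine, A(1,3) strain with the pyrrolidine ring forces the C4 methyl pseudoaxial, which this cis-decalin can offer only on the β face (an axial 4α-methyl would be syn-diaxial to C9), so the epimers should drain to the 4β enamine, and buffered hydrolysis protonates C2, not C4.

Step 11
Reactants: 20 the 4β-methyl hydroxy ketone
Product: 21 4β,5β-dimethyl-10βH-decal-6-ene-3β,8-diol (C8 epimers)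
Conditions: LiBH(s-Bu)3 (2.5 equiv), THF, −78 °C; aq. NH4Cl
Reagents that add atoms: none
Why: ketone reduction with a bulky trialkylborohydride, which delivers hydride to C3 anti to the neighbouring C4 methyl and from the α face that the C15 methyl does not screen, giving the cis-3,4 relationship with the hydroxyl β (3S).

Step 12
Reactants: 21 the diol
Product: 22 (3S,4R,5R,10R)-3-hydroxy-4,5-dimethyl-decal-6-en-8-one (3β-hydroxy, 10βH)
Conditions: activated MnO2 (excess), CH2Cl2, 25 °C
Reagents that add atoms: none
Why: allylic oxidation with MnO2, which converts the allylic C8 alcohol to the enone and leaves the saturated, hindered C3 alcohol untouched.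

Step 13
Reactants: 22 the hydroxy enone
Product: 23 3β-hydroxy-7-iodo-4β,5β-dimethyl-10βH-decal-6-en-8-one
Conditions: I2 (2 equiv), pyridine/CH2Cl2 1:1, 0 to 25 °C; aq. Na2S2O3
Reagents that add atoms: iodine, [I][I]
Why: α-iodination of the enone by the iodine–pyridine protocol (Baylis–Hillman-type addition of pyridine at C6, iodination of the enolate at C7, elimination), which tolerates the free alcohol and is known for enones with a quaternary γ-carbon.

Step 14
Reactants: 23 the iodo enone; 24 methyl 2-chloropropanoate (racemic)
Product: 25 methyl (3S,4R,5R,10R,11R)-3-hydroxy-8-oxoeremophil-6-en-12-oate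
Conditions: NiBr2(dme) (10 mol %), C2-symmetric 4,4'-di(heptan-4-yl)-4,4',5,5'-tetrahydro-2,2'-bioxazole (12 mol %, the one antipode that gives 11R), Mn powder (3 equiv), DMA, 0 °C
Reagents that add atoms: none
Why: Proposed new method: nickel-catalysed enantioconvergent reductive cross-coupling of an α-iodo enone with a racemic α-chloro ester, in which zerovalent nickel inserts into the C7–I bond, chlorine abstraction from 24 by a monovalent nickel species gives a planar α-ester radical (erasing the configuration of the chloride), the radical is captured at the alkenylnickel centre, and reductive elimination from trivalent nickel forms C7–C11 inside the chiral pocket of the bi(oxazoline) ligand, which should select 11R independently of the remote ring stereocentres while Mn returns nickel to the low-valent state; the closest known reactions are the nickel-catalysed enantioconvergent reductive arylation of racemic α-chloro esters with aryl iodides and the enantioconvergent alkenylation of racemic α-halo esters with alkenyl-metal reagents.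

Step 15
Reactants: 26 angelic acid
Product: 27 (Z)-2-methylbut-2-enoic 2,4,6-trichlorobenzoic anhydride
Conditions: 2,4,6-Cl3C6H2COCl (1.0 equiv), Et3N (1.0 equiv), toluene, 0 to 25 °C; filtration; concentration
Reagents that add atoms: 2,4,6-trichlorobenzoyl chloride, O=C(Cl)c1c(Cl)cc(Cl)cc1Cl
Why: mixed anhydride formation (Yamaguchi reagent) at low temperature without a nucleophilic catalyst, so that the Z geometry of angelic acid is retained.

Step 16
Reactants: 25 the hydroxy ester; 27 the mixed anhydride
Product: 28 methyl (3S,4R,5R,10R,11R)-3-[(Z)-2-methylbut-2-enoyloxy]-8-oxoeremophil-6-en-12-oate (CNP0323033.1)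
Conditions: 27 (2 equiv), solid NaHCO3 (3 equiv), toluene, 80 °C; dilute HCl wash
Reagents that add atoms: none
Why: Yamaguchi-type acylation with the preformed mixed anhydride, in which the hindered trichlorobenzoyl carbonyl directs the C3 hydroxyl to the angeloyl carbonyl and the absence of soluble amine and of acylpyridinium catalysis should avoid both isomerisation to the tiglate and epimerisation at C11.

**Compound list**

1 | 2,3-dimethylanisole | COc1cccc(C)c1C | starting material
2 | 1-methoxy-2,3-dimethylcyclohexa-1,4-diene | COC1=C(C)C(C)C=CC1 | intermediate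
3 | 1-methoxy-2,3-dimethylcyclohexa-1,3-diene | COC1=C(C)C(C)=CCC1 | intermediate
4 | 3-acryloyl-1,3-oxazolidin-2-one | C=CC(=O)N1CCOC1=O | starting material
5 | 3-{[(1R,2R,4R)-1-methoxy-5,6-dimethylbicyclo[2.2.2]oct-5-en-2-yl]carbonyl}-1,3-oxazolidin-2-one (acyl syn to the alkene bridge) | O=C(N1CCOC1=O)[C@@H]1C[C@H]2CC[C@]1(OC)C(C)=C2C | intermediate
6 | (1R,2R,4R)-1-methoxy-5,6-dimethylbicyclo[2.2.2]oct-5-ene-2-carboperoxoic acid (not isolated) | OOC(=O)[C@@H]1C[C@H]2CC[C@]1(OC)C(C)=C2C | intermediate
7 | (1R,2R,4R)-1-methoxy-5,6-dimethylbicyclo[2.2.2]oct-5-ene-2-carboxylic acid | OC(=O)[C@@H]1C[C@H]2CC[C@]1(OC)C(C)=C2C | intermediate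
8 | dilithium enediolate of acid 7 (not isolated) | [Li+].[Li+].[O-]C([O-])=C1C[C@H]2CC[C@]1(OC)C(C)=C2C | intermediate
9 | (1S,4R)-2-hydroperoxy-1-methoxy-5,6-dimethylbicyclo[2.2.2]oct-5-ene-2-carboxylic acid, C2 epimers (not isolated) | OOC1(C(O)=O)C[C@H]2CC[C@]1(OC)C(C)=C2C | intermediate
10 | (1S,4R)-1-methoxy-5,6-dimethylbicyclo[2.2.2]oct-5-en-2-one | O=C1C[C@H]2CC[C@]1(OC)C(C)=C2C | intermediate
11 | vinylmagnesium bromide | C=C[Mg]Br | starting material
12 | (1S,2R,4R)-1-methoxy-5,6-dimethyl-2-vinylbicyclo[2.2.2]oct-5-en-2-ol (vinyl syn to the alkene bridge) | O[C@@]1(C=C)C[C@H]2CC[C@]1(OC)C(C)=C2C | intermediate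
13 | potassium alkoxide of 12 (not isolated) | [K+].[O-][C@@]1(C=C)C[C@H]2CC[C@]1(OC)C(C)=C2C | intermediate
14 | potassium enolate of the cis-decalin: C3=C4 methyl enol ether, C7=C8 enolate, 4,5-dimethyl, C15 and H10 β (not isolated) | [K+].COC1=C(C)[C@@]2(C)CC=C([O-])C[C@H]2CC1 | intermediate
15 | cis-decalin bis(enol ether): (4aS,8aR)-3-methoxy-4,4a-dimethyl-7-(trimethylsilyloxy)-1,2,4a,5,8,8a-hexahydronaphthalene (target numbering: C3=C4 methyl enol ether, C7=C8 silyl enol ether, C15 and H10 β) | COC1=C(C)[C@@]2(C)CC=C(O[Si](C)(C)C)C[C@H]2CC1 | intermediate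
16 | 3-methoxy-4,5β-dimethyl-10βH-decalin-3,6-dien-8-one | COC1=C(C)[C@@]2(C)C=CC(=O)C[C@H]2CC1 | intermediate
17 | 3-methoxy-4,5β-dimethyl-10βH-decalin-3,6-dien-8-ol (C8 epimers) | COC1=C(C)[C@@]2(C)C=CC(O)C[C@H]2CC1 | intermediate
18 | 8-hydroxy-4,5β-dimethyl-10βH-decal-6-en-3-one, C4 and C8 epimers (not isolated) | O=C1C(C)[C@@]2(C)C=CC(O)C[C@H]2CC1 | intermediate
19 | pyrrolidine enamine: 3-(pyrrolidin-1-yl)-4β,5β-dimethyl-10βH-decalin-2,6-dien-8-ol (not isolated) | N1(CCCC1)C1=CC[C@@H]2CC(O)C=C[C@]2(C)[C@H]1C | intermediate
20 | 8-hydroxy-4β,5β-dimethyl-10βH-decal-6-en-3-one (C8 epimers) | O=C1[C@H](C)[C@@]2(C)C=CC(O)C[C@H]2CC1 | intermediate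
21 | 4β,5β-dimethyl-10βH-decal-6-ene-3β,8-diol (C8 epimers) | O[C@H]1CC[C@@H]2CC(O)C=C[C@]2(C)[C@H]1C | intermediate
22 | (3S,4R,5R,10R)-3-hydroxy-4,5-dimethyl-decal-6-en-8-one | O[C@H]1CC[C@@H]2CC(=O)C=C[C@]2(C)[C@H]1C | intermediate
23 | 3β-hydroxy-7-iodo-4β,5β-dimethyl-10βH-decal-6-en-8-one | O[C@H]1CC[C@@H]2CC(=O)C(I)=C[C@]2(C)[C@H]1C | intermediate
24 | methyl 2-chloropropanoate (racemic) | CC(Cl)C(=O)OC | starting material
25 | methyl (3S,4R,5R,10R,11R)-3-hydroxy-8-oxoeremophil-6-en-12-oate | O[C@H]1CC[C@@H]2CC(=O)C([C@@H](C)C(=O)OC)=C[C@]2(C)[C@H]1C | intermediate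
26 | angelic acid, (Z)-2-methylbut-2-enoic acid | C/C=C(/C)C(=O)O | starting material
27 | (Z)-2-methylbut-2-enoic 2,4,6-trichlorobenzoic anhydride | C/C=C(/C)C(=O)OC(=O)c1c(Cl)cc(Cl)cc1Cl | intermediate
28 | methyl (3S,4R,5R,10R,11R)-3-[(Z)-2-methylbut-2-enoyloxy]-8-oxoeremophil-6-en-12-oate | C/C=C(/C)C(=O)O[C@H]1CC[C@@H]2CC(=O)C([C@@H](C)C(=O)OC)=C[C@]2(C)[C@H]1C | target

**Count and risks**

Total step count: 16. Longest linear sequence: 15 (steps 1–14 and 16; step 15 is a one-step side branch).

Step 14 (proposed coupling). Protodeiodination or homocoupling of the alkenylnickel species may outrun capture of the ester radical, and catalyst control at C11 may be weak. The fallback sets out from 23 and uses a palladium-catalysed Negishi-type coupling with the Reformatsky reagent BrZnCH(CH3)CO2Me (Pd(dba)2, P(t-Bu)3, THF, 25 °C), a known coupling of zinc ester enolates with alkenyl halides. It is not selective at C11 and should give 25 together with its C11 epimer, methyl (3S,4R,5R,10R,11S)-3-hydroxy-8-oxoeremophil-6-en-12-oate F1. The epimers are separated by preparative HPLC and the route is rejoined at 25.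

Step 10 (C4 control). Enamine formation at the hindered C3 carbonyl may be slow, equilibration between the C4 epimers may stay incomplete, or the allylic hydroxyl may ionise under the acidic reflux. The fallback sets out from 17: hydrolysis with aqueous oxalic acid and isolation of the epimer mixture 18, then direct reduction with LiBH(s-Bu)3. This reagent attacks each epimer anti to its C4 methyl and should therefore give only the two cis-3,4 diols, 21 and the 3α-hydroxy-4α-methyl diol 4α,5β-dimethyl-10βH-decal-6-ene-3α,8-diol F2. Chromatographic separation returns the route to 21.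

Step 3 (asymmetric Diels–Alder). The Lewis acid may degrade the acid-sensitive methoxydiene, or the tetrasubstituted diene terminus may erode endo and facial selectivity. The fallback sets out from 3: thermal Diels–Alder reaction with methyl acrylate (toluene, 110 °C, radical inhibitor) and chromatographic isolation of the endo ester, racemic methyl (1R*,2R*,4R*)-1-methoxy-5,6-dimethylbicyclo[2.2.2]oct-5-ene-2-carboxylate F3. Saponification (LiOH, THF/H2O) gives the racemic acid F4, which is resolved by crystallisation of the 1-phenylethylammonium salt of the (1R,2R,4R) acid F5; the amine is used as the enantiomer with which this salt proves the less soluble. Acidification returns the route to 7.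

Further compounds
F1 | step 14 | methyl (3S,4R,5R,10R,11S)-3-hydroxy-8-oxoeremophil-6-en-12-oate | O[C@H]1CC[C@@H]2CC(=O)C([C@H](C)C(=O)OC)=C[C@]2(C)[C@H]1C
F2 | step 10 | 4α,5β-dimethyl-10βH-decal-6-ene-3α,8-diol (C8 epimers) | O[C@@H]1CC[C@@H]2CC(O)C=C[C@]2(C)[C@@H]1C
F3 | step 3 | racemic methyl (1R*,2R*,4R*)-1-methoxy-5,6-dimethylbicyclo[2.2.2]oct-5-ene-2-carboxylate (one enantiomer drawn) | COC(=O)[C@@H]1C[C@H]2CC[C@]1(OC)C(C)=C2C
F4 | step 3 | racemic (1R*,2R*,4R*)-1-methoxy-5,6-dimethylbicyclo[2.2.2]oct-5-ene-2-carboxylic acid (one enantiomer drawn) | OC(=O)[C@@H]1C[C@H]2CC[C@]1(OC)C(C)=C2C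
F5 | step 3 | 1-phenylethylammonium (1R,2R,4R)-1-methoxy-5,6-dimethylbicyclo[2.2.2]oct-5-ene-2-carboxylate (amine as a single enantiomer; the SMILES omits its configuration) | CC([NH3+])c1ccccc1.[O-]C(=O)[C@@H]1C[C@H]2CC[C@]1(OC)C(C)=C2C
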